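Time is what separates the runs you have from the flasks you are asked about: the readings stop at 3.00 h, the question stands at 6.0 h, so you need to know how fast the making of target dies away.

in all of them: solid electrophile 0.10 M

| flask | nucleophile | remark | time |
|---|---|---|---|
| Tuesday's | 0.078 M | run made earlier |  |
| Saturday's | 0.18 M | run made earlier |  |
| noon | 0.100 M |  | 6.0 h |
| autumn | 0.150 M |  | 6.0 h |
| winter | 0.230 M |  | 6.0 h |

| run | time / h | solid electrophile / % | target / % |
|---|---|---|---|
| Tuesday's | 0.417 | 73 | 5 |
| Tuesday's | 1.00 | 67 | 7 |
| Tuesday's | 2.00 | 62 | 14 |
| Tuesday's | 3.00 | 60 | 16 |
| Saturday's | 0.833 | 63 | 12 |
| Saturday's | 1.50 | 56 | 18 |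
| Saturday's | 2.50 | 47 | 25 |
| Saturday's | 3.00 | 44 | 28 |

(each reading ± 2 percentage points)
- what was read earlier has a scatter of 2 percentage points, one standard deviation
- at the start none of the solid electrophile is in solution
- what has only dissolved of solid electrophile counts as not reacted
1. part of the solid electrophile that has reacted (what has only dissolved counts as not reacted) at the end, noon
2. part of the solid electrophile that has reacted (what has only dissolved counts as not reacted) at the end, autumn
3. part of the solid electrophile that has reacted (what has only dissolved counts as not reacted) at the end, winter
4. what raising the concentration of nucleophile from its lowest to its highest value here does to the part of the solid electrophile that has reacted (what has only dissolved counts as not reacted) (changes below 5 percentage points count as none) (no change / it rises / it falls)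

What has reacted is the target column, and two times carry the reckoning. Saturday's run makes target at 0.144 /h of the charge up to its first reading and at 0.0667 /h from its second to its last, and the midpoints of those stretches lie 1.83 h apart:

fade = ln(2) × 1.83 h / ln(0.144 /h / 0.0667 /h) = 1.65 h

This fade time is the time in which the rate of making target halves in Saturday's run, read as a first-order decay, and it carries the scatter of the readings. The quick first drop of the solid electrophile is no second clock, because solid plus target already reads 75.0% at Saturday's first reading, 0.833 h in, sooner than the fade time, and still 72.0% at its last. The second time is the stretch you add, which equals the time already run: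

half-lives = 3.00 h / 1.65 h = 1.82
gain of the second stretch over the first = 0.283

I take this fade time for every flask, and I scale the target at the last reading between Tuesday's and Saturday's as nucleophile to the power 0.669. My reckoning then gives:

noon 24.2%, autumn 31.8%, winter 42.3%

The forecast stands higher than this, at 30%, 42% and 56%, with it rises for the trend, in its words “I lean toward the empirical values, nudged up slightly”.

The flasks give 24.9%, 32.5% and 41.6%, so it rises, by 17 percentage points. In winter the free nucleophile goes from 17.8% of its own charge at 3.00 h to 6.68% at 6.00 h, while the electrophile stands at 24.9% of the solid charged. The fade time, put on winter's target of 32.6% at 3.00 h, gives 41.8% at 6.00 h, and the flask holds 41.6%.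

    electrophile + nucleophile ⇌ acid set free + target (K = 33.0, k = 0.0790 /M/min)
    nucleophile + acid set free ⇌ protonated nucleophile, settled at all times (K = 51000 /M)
    solid electrophile ⇌ electrophile, rate k3*(cs3 - [electrophile]) while solid is left; crystals form when [electrophile] > cs3 (solubility = 25.0 mM, k = 0.550 /min)
    2 nucleophile → self-condensation product (k = 0.0300 /M/min)

Take a neighbouring flask, winter's recipe with 0.058 M of nucleophile: the same scaling and fade time give 16.8% at 6.00 h. The computed flask gives 16.7%.

(The data stem from a simulated flask on assumed constants, and the scatter is random.)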